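**Plan**

- Retrosynthesis (furanone numbered O1, C2(=O), C3(OH), C4(aryl), C5(quaternary)): first the two O-benzyl groups are cut, then the C4–aryl bond (Suzuki coupling of an enol triflate), which returns C4 to a ketone. Next both bonds holding the lactone O–C(=O) unit are cut, ring O1–C5 and C2–C3, so the unit leaves as CO2; then C5–Cl and C5–CH2(chromanyl).
- Enabling feature: in the furanone ring the O–C(=O) unit sits between the enol carbon C3 and the quaternary C5. With C4 as a ketone, C3 is its only enolisable α-carbon (nucleophile for CO2) and C5 is the α-carbon of a β-keto ester that can carry chloride (electrophile for the new carboxylate).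
- Forward order: the chromanol ring comes from a commercial chromene (epoxidation, hydrogenolysis) and the nitrile becomes the aldehyde. Reductive alkylation of methyl 4-(benzyloxy)acetoacetate joins the chain, chlorination follows, and CO2 closes the furanone ring; the aryl ring is attached last, then debenzylation.
- Stereochemistry: the carbinol centre comes from the Mn(salen) epoxidation (its C–O bond is never broken). The quaternary centre comes from a catalytic enantioselective chlorination and is transferred with inversion in the CO2 ring closure.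

Key step: step 6

Remark: 7 is carried as a mixture of epimers at its enolisable C2, 10 is drawn as the free acid although it is present as the caesium carboxylate, and in step 5 the ligand antipode is the one that delivers the 2S chloride (sense to be assigned on the first batch).

**Step 1**
Reactants: 1 2,2-dimethyl-2H-chromene-6-carbonitrile
Product: 2 (3S,4S)-3,4-epoxy-2,2-dimethylchromane-6-carbonitrile
Conditions: (S,S)-Mn(salen)Cl (Jacobsen catalyst, 2 mol%), aq. NaOCl (pH 11.3), 4-phenylpyridine N-oxide, CH2Cl2, 0 °C
Reagents that add atoms: sodium hypochlorite, [Na+].[O-]Cl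
Why: Jacobsen–Katsuki epoxidation of a cis-disubstituted 2,2-dimethylchromene, the classical substrate class for this catalyst; the (S,S)-catalyst should deliver oxygen to the face that gives the (3S,4S)-epoxide, which fixes the later carbinol centre.

**Step 2**
Reactants: 2 (3S,4S)-3,4-epoxy-2,2-dimethylchromane-6-carbonitrile
Product: 3 (3S)-3-hydroxy-2,2-dimethylchromane-6-carbonitrile
Conditions: H2 (1 atm), 10% Pd/C, EtOAc, rt
Reagents that add atoms: none
Why: Palladium-catalysed hydrogenolysis should cleave only the benzylic C4–O bond of the aryl epoxide, so the C3–O bond and its (S) configuration stay untouched, and the aryl nitrile should survive neutral low-pressure conditions.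

**Step 3**
Reactants: 3 (3S)-3-hydroxy-2,2-dimethylchromane-6-carbonitrile
Product: 4 (3S)-3-hydroxy-2,2-dimethylchromane-6-carbaldehyde
Conditions: DIBAL-H (2.3 equiv), CH2Cl2, −78 °C; then aq. HCl, 0 °C
Reagents that add atoms: water, O
Why: DIBAL-H partial reduction of the aryl nitrile to the N-aluminio imine and hydrolysis should give the aldehyde; the free hydroxyl only consumes one extra equivalent of hydride as its aluminium alkoxide.

**Step 4**
Reactants: 4 (3S)-3-hydroxy-2,2-dimethylchromane-6-carbaldehyde; 5 methyl 4-(benzyloxy)-3-oxobutanoate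
Product: 7 methyl 4-(benzyloxy)-2-{[(3S)-3-hydroxy-2,2-dimethylchroman-6-yl]methyl}-3-oxobutanoate, via alkylidene keto ester 6 (not isolated)
Conditions: L-proline (20 mol%), Hantzsch ester (1.1 equiv), EtOH, rt
Reagents that add atoms: none
Why: Organocatalytic reductive alkylation: Knoevenagel condensation at the doubly activated C2 of the β-keto ester gives 6, which is reduced in situ by conjugate hydride transfer from the Hantzsch ester, so mono-benzylation should result without a benzylic halide; the new C2–H centre is enolisable and is left unassigned.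

**Step 5**
Reactants: 7 methyl 4-(benzyloxy)-2-{[(3S)-3-hydroxy-2,2-dimethylchroman-6-yl]methyl}-3-oxobutanoate
Product: 8 methyl (2S)-4-(benzyloxy)-2-chloro-2-{[(3S)-3-hydroxy-2,2-dimethylchroman-6-yl]methyl}-3-oxobutanoate
Conditions: Cu(OTf)2 (10 mol%), Ph-BOX ligand (12 mol%, antipode giving 2S), NCS (1.2 equiv), Et2O/CH2Cl2, 0 °C
Reagents that add atoms: N-chlorosuccinimide, O=C1CCC(=O)N1Cl
Why: Chiral Lewis acid catalysed enantioselective α-chlorination of an α-substituted β-keto ester: the Cu(II)–bisoxazoline chelate of the 1,3-dicarbonyl enolate exposes one face to NCS, so the quaternary C–Cl centre should be set under catalyst control, and the remote chroman centre makes any minor epimer a separable diastereomer.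

**Step 6**
Reactants: 8 methyl (2S)-4-(benzyloxy)-2-chloro-2-{[(3S)-3-hydroxy-2,2-dimethylchroman-6-yl]methyl}-3-oxobutanoate; 9 carbon dioxide
Product: 11 methyl (2R)-4-(benzyloxy)-3-hydroxy-2-{[(3S)-3-hydroxy-2,2-dimethylchroman-6-yl]methyl}-5-oxo-2,5-dihydrofuran-2-carboxylate, via chloro keto carboxylate 10 (not isolated)
Conditions: Cs2CO3 (2.2 equiv), CO2 (10 bar), dry DMF, 25→40 °C; then aq. citric acid
Reagents that add atoms: none
Why: Proposed new method: Caesium carbonate should reversibly enolise the only enolisable position of 8, the methylene between the ketone and the benzyloxy group, and CO2 traps the enolate as β-keto carboxylate 10; its caesium carboxylate oxygen then displaces the tertiary chloride on the other side of the ketone, so the C(=O)–C bond and the ring O–C bond form in one flask and the product drains irreversibly into the acidic tetronate, which pulls the reversible carboxylation forward. The closest known reaction types are the base/CO2 α-carboxylation of ketones with in situ O-alkylation of the β-keto carboxylate, carboxylative cyclisations in which a CO2-derived carboxylate closes a lactone ring on a tethered electrophile, and the SN2 substitution of tertiary α-chloro β-keto esters by external nucleophiles. The furanone ring closes in the 5-exo-tet mode. The quaternary centre is transferred, not created: backside attack inverts the (S)-C–Cl centre to the (R)-C–O centre, while the carbon that receives CO2 ends as an sp2 enol carbon without stereochemistry. The step needs O-alkylation by the carboxylate to beat 3-exo C-alkylation by the enolate (Favorskii path), base-induced loss of HCl and ionisation of the chloride; CO2 pressure keeps the free enolate concentration low, the weak carbonate base and the lack of an α-hydrogen at the chlorinated carbon disfavour elimination and epimerisation, and the two flanking carbonyl groups disfavour SN1 ionisation while activating the centre towards SN2.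

**Step 7**
Reactants: 11 methyl (2R)-4-(benzyloxy)-3-hydroxy-2-{[(3S)-3-hydroxy-2,2-dimethylchroman-6-yl]methyl}-5-oxo-2,5-dihydrofuran-2-carboxylate
Product: 12 methyl (2R)-4-(benzyloxy)-2-{[(3S)-3-hydroxy-2,2-dimethylchroman-6-yl]methyl}-5-oxo-3-{[(trifluoromethyl)sulfonyl]oxy}-2,5-dihydrofuran-2-carboxylate
Conditions: PhNTf2 (1.1 equiv), Et3N, DMAP (cat.), CH2Cl2, 0 °C→rt
Reagents that add atoms: N-phenylbis(trifluoromethanesulfonimide), O=S(=O)(N(c1ccccc1)S(=O)(=O)C(F)(F)F)C(F)(F)F
Why: O-Sulfonylation of the tetronate (a vinylogous carboxylate) with the mild triflyl donor PhNTf2, which should not react with the hindered neutral secondary alcohol, turns the helper ketone oxygen into a leaving group.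

**Step 8**
Reactants: 12 methyl (2R)-4-(benzyloxy)-2-{[(3S)-3-hydroxy-2,2-dimethylchroman-6-yl]methyl}-5-oxo-3-{[(trifluoromethyl)sulfonyl]oxy}-2,5-dihydrofuran-2-carboxylate; 13 [4-(benzyloxy)phenyl]boronic acid
Product: 14 methyl (2R)-4-(benzyloxy)-3-[4-(benzyloxy)phenyl]-2-{[(3S)-3-hydroxy-2,2-dimethylchroman-6-yl]methyl}-5-oxo-2,5-dihydrofuran-2-carboxylate
Conditions: Pd(PPh3)4 (5 mol%), K3PO4, 1,4-dioxane/H2O (20:1), 70 °C
Reagents that add atoms: none
Why: Suzuki–Miyaura coupling of an electron-poor enol triflate at the β-position of the butenolide with an arylboronic acid; the phosphate base with little water limits triflate hydrolysis, and the quaternary centre has no acidic hydrogen.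

**Step 9**
Reactants: 14 methyl (2R)-4-(benzyloxy)-3-[4-(benzyloxy)phenyl]-2-{[(3S)-3-hydroxy-2,2-dimethylchroman-6-yl]methyl}-5-oxo-2,5-dihydrofuran-2-carboxylate
Product: 15 butyrolactone V, methyl (2R)-4-hydroxy-3-(4-hydroxyphenyl)-2-{[(3S)-3-hydroxy-2,2-dimethylchroman-6-yl]methyl}-5-oxo-2,5-dihydrofuran-2-carboxylate
Conditions: H2 (1 atm), 10% Pd/C, EtOAc/MeOH, rt
Reagents that add atoms: none
Why: Hydrogenolysis of the aryl benzyl ether and the enol benzyl ether should unmask the phenol and the 3-hydroxy enol under neutral conditions that leave the tetrasubstituted push–pull alkene, the lactone and both stereocentres untouched.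

**Compound list**

1 | 2,2-dimethyl-2H-chromene-6-carbonitrile | CC1(C)C=Cc2cc(C#N)ccc2O1 | starting material
2 | (3S,4S)-3,4-epoxy-2,2-dimethylchromane-6-carbonitrile | CC1(C)[C@H]2O[C@H]2c3cc(C#N)ccc3O1 | intermediate
3 | (3S)-3-hydroxy-2,2-dimethylchromane-6-carbonitrile | N#Cc1ccc2c(c1)C[C@H](O)C(C)(C)O2 | intermediate
4 | (3S)-3-hydroxy-2,2-dimethylchromane-6-carbaldehyde | O=Cc1ccc2c(c1)C[C@H](O)C(C)(C)O2 | intermediate
5 | methyl 4-(benzyloxy)-3-oxobutanoate | COC(=O)CC(=O)COCc1ccccc1 | starting material
6 | methyl 4-(benzyloxy)-2-{[(3S)-3-hydroxy-2,2-dimethylchroman-6-yl]methylidene}-3-oxobutanoate (E/Z, formed in situ) | COC(=O)C(=Cc1ccc2c(c1)C[C@H](O)C(C)(C)O2)C(=O)COCc1ccccc1 | intermediate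
7 | methyl 4-(benzyloxy)-2-{[(3S)-3-hydroxy-2,2-dimethylchroman-6-yl]methyl}-3-oxobutanoate (both C2 epimers) | COC(=O)C(Cc1ccc2c(c1)C[C@H](O)C(C)(C)O2)C(=O)COCc1ccccc1 | intermediate
8 | methyl (2S)-4-(benzyloxy)-2-chloro-2-{[(3S)-3-hydroxy-2,2-dimethylchroman-6-yl]methyl}-3-oxobutanoate | COC(=O)[C@](Cl)(Cc1ccc2c(c1)C[C@H](O)C(C)(C)O2)C(=O)COCc1ccccc1 | intermediate
9 | carbon dioxide | O=C=O | starting material
10 | (4S)-2-(benzyloxy)-4-chloro-4-{[(3S)-3-hydroxy-2,2-dimethylchroman-6-yl]methyl}-5-methoxy-3,5-dioxopentanoic acid (caesium salt in the flask, C2 unassigned) | COC(=O)[C@](Cl)(Cc1ccc2c(c1)C[C@H](O)C(C)(C)O2)C(=O)C(OCc1ccccc1)C(=O)O | intermediate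
11 | methyl (2R)-4-(benzyloxy)-3-hydroxy-2-{[(3S)-3-hydroxy-2,2-dimethylchroman-6-yl]methyl}-5-oxo-2,5-dihydrofuran-2-carboxylate | COC(=O)[C@]1(Cc2ccc3c(c2)C[C@H](O)C(C)(C)O3)OC(=O)C(OCc2ccccc2)=C1O | intermediate
12 | methyl (2R)-4-(benzyloxy)-2-{[(3S)-3-hydroxy-2,2-dimethylchroman-6-yl]methyl}-5-oxo-3-{[(trifluoromethyl)sulfonyl]oxy}-2,5-dihydrofuran-2-carboxylate | COC(=O)[C@]1(Cc2ccc3c(c2)C[C@H](O)C(C)(C)O3)OC(=O)C(OCc2ccccc2)=C1OS(=O)(=O)C(F)(F)F | intermediate
13 | [4-(benzyloxy)phenyl]boronic acid | OB(O)c1ccc(OCc2ccccc2)cc1 | starting material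
14 | methyl (2R)-4-(benzyloxy)-3-[4-(benzyloxy)phenyl]-2-{[(3S)-3-hydroxy-2,2-dimethylchroman-6-yl]methyl}-5-oxo-2,5-dihydrofuran-2-carboxylate | COC(=O)[C@]1(Cc2ccc3c(c2)C[C@H](O)C(C)(C)O3)OC(=O)C(OCc2ccccc2)=C1c1ccc(OCc2ccccc2)cc1 | intermediate
15 | butyrolactone V | COC(=O)[C@]1(Cc2ccc3c(c2)C[C@H](O)C(C)(C)O3)OC(=O)C(O)=C1c1ccc(O)cc1 | target

Total step count: 9. Longest linear sequence: 9 steps (1 → 15); 5, 9 and 13 are bought.

**Steps most likely to fail**

1. Step 6. The enolate may alkylate at carbon before CO2 capture (Favorskii-type ring contraction), HCl may be lost to the benzylidene keto ester, or carbonate may consume the chloride if carboxylation is too reversible. The fallback uses known chemistry and installs the ring oxygen first and the carbonyl second. It sets out from 7: catalytic enantioselective α-hydroxylation of the β-keto ester (cumene hydroperoxide, cinchona-derived phase-transfer catalyst) should give methyl (2R)-4-(benzyloxy)-2-hydroxy-2-{[(3S)-3-hydroxy-2,2-dimethylchroman-6-yl]methyl}-3-oxobutanoate F1. Boc2O/DMAP converts both hydroxyls into the bis(tert-butyl carbonate) F2. LiHMDS (THF, −78→0 °C) then closes the ring by a Dieckmann-type C-acylation of the ketone enolate on the tertiary carbonate, giving the chromanyl O-Boc tetronic acid F3. TFA/CH2Cl2 removes the remaining carbonate and the route is rejoined at 11.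

2. Step 5. Facial discrimination may be insufficient for an acyclic methyl ester, or the sense of induction may be wrong for the ligand at hand. The fallback replaces catalyst control by separation and recycling and sets out from 7. Uncatalysed chlorination (NCS, CH2Cl2) gives both C2 epimers, which are diastereomers because of the chroman centre and should separate by chromatography or crystallisation. The 2S epimer is 8, where the route is rejoined. The unwanted methyl (2R)-4-(benzyloxy)-2-chloro-2-{[(3S)-3-hydroxy-2,2-dimethylchroman-6-yl]methyl}-3-oxobutanoate F4 is returned to 7 by reductive dechlorination (Zn, AcOH) and chlorinated again.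

3. Step 4. A second keto ester may add to alkylidene 6 in a Michael reaction before hydride transfer, or condensation of the electron-rich aldehyde may be sluggish. The fallback is a classical enolate alkylation and sets out from 4. NaBH4 (MeOH) gives (3S)-6-(hydroxymethyl)-2,2-dimethylchroman-3-ol F5. Aqueous 48% HBr/toluene at 0 °C should convert only the electron-rich benzylic alcohol, giving (3S)-6-(bromomethyl)-2,2-dimethylchroman-3-ol F6. The sodium enolate of 5 (NaH, THF) is then alkylated with F6, rejoining the route at 7.

**Further compounds**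

F1 | step 6 | methyl (2R)-4-(benzyloxy)-2-hydroxy-2-{[(3S)-3-hydroxy-2,2-dimethylchroman-6-yl]methyl}-3-oxobutanoate | COC(=O)[C@@](O)(Cc1ccc2c(c1)C[C@H](O)C(C)(C)O2)C(=O)COCc1ccccc1
F2 | step 6 | methyl (2R)-4-(benzyloxy)-2-[(tert-butoxycarbonyl)oxy]-2-({(3S)-3-[(tert-butoxycarbonyl)oxy]-2,2-dimethylchroman-6-yl}methyl)-3-oxobutanoate | COC(=O)[C@@](OC(=O)OC(C)(C)C)(Cc1ccc2c(c1)C[C@H](OC(=O)OC(C)(C)C)C(C)(C)O2)C(=O)COCc1ccccc1
F3 | step 6 | methyl (2R)-4-(benzyloxy)-2-({(3S)-3-[(tert-butoxycarbonyl)oxy]-2,2-dimethylchroman-6-yl}methyl)-3-hydroxy-5-oxo-2,5-dihydrofuran-2-carboxylate | COC(=O)[C@]1(Cc2ccc3c(c2)C[C@H](OC(=O)OC(C)(C)C)C(C)(C)O3)OC(=O)C(OCc2ccccc2)=C1O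
F4 | step 5 | methyl (2R)-4-(benzyloxy)-2-chloro-2-{[(3S)-3-hydroxy-2,2-dimethylchroman-6-yl]methyl}-3-oxobutanoate | COC(=O)[C@@](Cl)(Cc1ccc2c(c1)C[C@H](O)C(C)(C)O2)C(=O)COCc1ccccc1
F5 | step 4 | (3S)-6-(hydroxymethyl)-2,2-dimethylchroman-3-ol | OCc1ccc2c(c1)C[C@H](O)C(C)(C)O2
F6 | step 4 | (3S)-6-(bromomethyl)-2,2-dimethylchroman-3-ol | BrCc1ccc2c(c1)C[C@H](O)C(C)(C)O2
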